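1. A flask that turned substrate wholly into target could not have stood still short of the charge, yet the grey run read 75.1 %, 74.6 % and 75.6 % at 5.00 d, 6.00 d and 8.00 d. So I reckoned with what was left over and not with what was made: on average, target stood at a fraction 0.751 of the charge, which left a fraction 0.249 somewhere else.

| setting | grey | teal | flask |
|---|---|---|---|
| substrate | 0.074 M | 0.11 M | 0.074 M |
| free catalyst | 10 mol% | 10 mol% | 10 mol% |
| temperature | 50 °C | 45 °C | 50 °C |
| remark | the very flask that is asked about, followed so far | run made earlier |  |
| time |  |  | 8.0 d |

grey run (percent of the substrate charged)

| time / d | target / % |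
|---|---|
| 1.25 | 34.6 |
| 2.50 | 59.7 |
| 3.00 | 65.9 |
| 5.00 | 75.1 |
| 6.00 | 74.6 |
| 8.00 | 75.6 |

teal run (percent of the substrate charged)

| time / h | target / % |
|---|---|
| 6.00 | 2.6 |
| 12.0 | 8.0 |
| 15.0 | 9.8 |
| 20.0 | 13.6 |
| 30.0 | 23.2 |
| 40.0 | 29.2 |

(scatter of a reading: 0.5 percentage points)

- target, in percent of the substrate first charged, at 8.0 d
- what to do for the largest gain in target; "none" if nothing gains more than 2 percentage points (summer / noon / winter / autumn / none)
- target present, with what was taken out counted in, in percent of the substrate first charged, after noon
- target present, with what was taken out counted in, in percent of the substrate first charged, after winter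

- summer: change nothing and wait 4.0 d more
- noon: at 8.0 d take out 90 % of the target then present, then wait 4.0 d
- winter: at 8.0 d raise the temperature by 10 K, then wait 4.0 d
- autumn: at 8.0 d add free catalyst, 100 % of the amount charged, then wait 4.0 d

- target taken out counts as made
- the numbers in the tables scatter by 0.5 percentage points (one standard deviation)
- additions bring no volume worth counting

2. Dividing the one by the other gave 3.02 for the grey run. I called this the split, the parts of target per part left over at the standstill; if the leftover went by a side road, it is a selectivity factor.

3. First extreme: the leftover is substrate in balance with target. Noon then restarts the flask, and what remains in it returns to the same fraction, for a gain of 17 percentage points. A catalyst moves no balance, so in this version the split stays the same at any loading.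

4. Second extreme: the leftover took a side road with no way back. Noon then gains nothing, and the split is one rate over another, so it follows the loading of free catalyst.

5. The grey flask had to lie between these, since a way back can be fast, slow or absent. Both runs had 10 mol%, so they did not show what the loading does to the split. The readings of the tail drifted by 0.67 points per 4.0 d, less than the 2 points that counts. I bet on the slow end, without proof: now at 75.1 %, best "none", and no number for winter.

The forecast, holding “this is an equilibrium”, gave 75.3 %, chose noon, and put noon at 91.5 % and winter at 74 %.

The flask gave 75.7 % and best winter: winter gained 6.1 points, noon 1.3 points, summer 1.3 points, autumn 1.5 points, with 77.0 % after noon and 81.9 % after winter. My bet parted from the flask at winter.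

    catalyst intermediate B → free catalyst + target (k = 0.0130 min⁻¹, Ea = 110 kJ mol⁻¹)
    substrate + free catalyst → catalyst intermediate A (k = 0.110 M⁻¹ min⁻¹, Ea = 52.0 kJ mol⁻¹)
    substrate ⇌ dormant form (K = 13.0, k = 1.40 × 10⁻⁴ min⁻¹, Ea = 122 kJ mol⁻¹, ΔH = −52.0 kJ mol⁻¹)
    catalyst intermediate A ⇌ catalyst intermediate B (K = 0.750, k = 0.00800 min⁻¹, Ea = 110 kJ mol⁻¹, ΔH = 26.0 kJ mol⁻¹)
    (constants at 50 °C)

At 8.00 d the grey flask held dormant form 23.9 % and substrate 0.286 %, and target over dormant form was 3.17, beside my split of 3.02. The neighbouring flask took 2.5 mol% of free catalyst, a quarter of the grey loading, with the other charges and the time held. The balance extreme keeps the split at 3.02; the side-road extreme scales it to 0.754. At 8.00 d the neighbour held target 39.5 %, dormant form 53.4 % and substrate 6.8 %, so target over dormant form was 0.739.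

Readings and results come from a simulation for substances that don't exist; the scatter is artificial.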